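## Retrosynthesis

1. Global hydrogenolysis of the 15 aryl benzyl ethers of the perbenzylated castalagin-type compound gives the target.
2. The perbenzylated compound comes from an intramolecular Pd C–H arylation. It joins the O5-(2-iodogalloyl) ring to the free ortho C–H of the O3 ring and closes the 11-membered biaryl lactone. The precursor comes from a Lewis-acid Friedel–Crafts hydroxyalkylation of the C1 aldehyde onto the O2-aryl ring, which closes the 6-membered C-aryl lactone and sets the C1 carbinol.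
3. That aldehyde, carrying the O5 2-iodogalloyl ester, comes from an N,N-dimethylhydrazone formed by ring-opening of perbenzylated pedunculagin (the 2,3:4,6-bis-HHDP glucopyranose lactol).
4. Both (S)-HHDP bridges are made by intramolecular Ullmann couplings on the ⁴C₁ phenyl thioglucoside template. The building blocks are phenyl 4,6-O-benzylidene-1-thio-β-D-glucopyranoside and 2-iodo-3,4,5-tris(benzyloxy)benzoic acid, which supplies all five galloyl units.
5. Ring-formation order: 2,3-HHDP, 4,6-HHDP, pyranose opening, C1-aryl lactone, then the galloyl(O5)–galloyl(O3) biaryl ring.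

Assumptions:
- The SMILES leaves the biaryl axes undefined, so I target the natural axes (both HHDP units S; NHTP axes as in castalagin).
- By CIP analysis C1 is R, which I take to be the castalagin (1α-OH) epimer.
- 3,4,5-Tris(benzyloxy)benzoic acid and phenyl 4,6-O-benzylidene-1-thio-β-D-glucopyranoside are commercially available.

## Route

**Step 1**
Reactants: 1 (3,4,5-tris(benzyloxy)benzoic acid)
Product: 2 (2-iodo-3,4,5-tris(benzyloxy)benzoic acid)
Conditions: NIS, cat. TFA, MeCN, 50 °C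
Reagents that add atoms: N-iodosuccinimide, O=C1CCC(=O)N1I
Why: Electrophilic aromatic iodination occurs at C2, which is ortho to CO2H and activated by the OBn groups. C2 and C6 are equivalent, so only one mono-iodide forms.

**Step 2**
Reactants: 3 (phenyl 4,6-O-benzylidene-1-thio-β-D-glucopyranoside), 2 (2.6 equiv)
Product: 4 (2,3-bis-O-(2-iodo-3,4,5-tribenzyloxybenzoyl) ester of 3)
Conditions: EDCI, DMAP, CH2Cl2, rt
Reagents that add atoms: none
Why: Steglich esterification of the free 2,3-diol, the only free hydroxyls, with no stereocentre change.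

**Step 3**
Reactants: 4
Product: 5 (2,3-O-(S)-hexabenzyl-HHDP-4,6-O-benzylidene thioglucoside)
Conditions: activated Cu powder, DMF, 120 °C
Reagents that add atoms: none
Why: Intramolecular Ullmann coupling of the two aryl iodides. The trans-diequatorial 2,3-diester on the benzylidene-locked ⁴C₁ ring bridges a 10-membered ring, which favours the (S) biaryl axis.

**Step 4**
Reactants: 5
Product: 6 (2,3-O-HHDP thioglucoside, 4,6-diol)
Conditions: 80% aq. AcOH, 70 °C
Reagents that add atoms: none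
Why: Acid-catalysed hydrolysis of the benzylidene acetal. The aryl esters, benzyl ethers and S-phenyl group survive.

**Step 5**
Reactants: 6, 2 (2.6 equiv)
Product: 7 (4,6-bis(2-iodogalloyl) ester of 6)
Conditions: EDCI, DMAP, CH2Cl2, rt
Reagents that add atoms: none
Why: Steglich esterification of O4 and O6.

**Step 6**
Reactants: 7
Product: 8 (phenyl 2,3:4,6-bis-O-[(S)-hexabenzyl-HHDP]-1-thio-β-D-glucopyranoside)
Conditions: activated Cu powder, DMF, 120 °C
Reagents that add atoms: none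
Why: Ullmann coupling with only one aryl-iodide pair present. The 4,6-bridge on the ⁴C₁ pyranose is strongly (S)-selective.

**Step 7**
Reactants: 8
Product: 9 (perbenzyl pedunculagin, lactol, α/β mixture)
Conditions: NBS, acetone/H2O (9:1), 0 °C
Reagents that add atoms: water, O
Why: NBS activates the thioglycoside (thiophilic hydrolysis) and water captures the oxocarbenium ion. The anomeric centre becomes a lactol and is destroyed later, so the α/β ratio does not matter.

**Step 8**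
Reactants: 9
Product: 10 (E-N,N-dimethylhydrazone of the open-chain aldehyde, free 5-OH)
Conditions: Me2NNH2, cat. AcOH, CH2Cl2/MeOH, rt
Reagents that add atoms: 1,1-dimethylhydrazine, CN(C)N
Why: Condensation with the open-chain tautomer traps the ring-opened form. O5 is freed, C1 is masked as an aldehyde equivalent, and C2–C5 are untouched.

**Step 9**
Reactants: 10, 2
Product: 11 (5-O-(2-iodo-3,4,5-tribenzyloxybenzoyl) hydrazone)
Conditions: 2, 2,4,6-Cl3C6H2COCl, Et3N, then DMAP, toluene, rt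
Reagents that add atoms: none
Why: Yamaguchi esterification acylates the only free hydroxyl, O5, so the chain can no longer re-close to a pyranose.

**Step 10**
Reactants: 11
Product: 12 (open-chain aldehyde)
Conditions: NaIO4, THF/pH 7 phosphate buffer, rt
Reagents that add atoms: water, O
Why: Oxidative cleavage of the N,N-dimethylhydrazone under neutral conditions releases the aldehyde. Base is avoided because the α- and β-acyloxy aldehyde is prone to epimerisation and elimination.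

**Step 11**
Reactants: 12
Product: 13 (C1-aryl lactone, 1R-OH, with the O5-galloyl aryl iodide)
Conditions: Sc(OTf)3 (20 mol%), CH2Cl2, −20 °C to rt
Reagents that add atoms: none
Why: Lewis-acid intramolecular Friedel–Crafts hydroxyalkylation of the free ortho C–H of the O2-galloyl ring forms the 6-membered lactone. The new C1 centre is set by the chair-like transition state, with the Lewis-acid-bound carbonyl oxygen placed away from the C2/C3 substituents, which I expect to give the (1R) carbinol.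

**Step 12**
Reactants: 13
Product: 14 (pentadeca-O-benzyl castalagin)
Conditions: Pd(OAc)2, PCy3·HBF4, K2CO3, PivOH, DMA, 120 °C
Reagents that add atoms: none
Why: Intramolecular Pd-catalysed direct C–H arylation (concerted metalation–deprotonation) joins the O5-galloyl aryl iodide to the free ortho C–H of the O3 ring. Macrocyclic strain fixes the new biaryl axis. It is run after Step 11 so that no base-sensitive aldehyde is present.

**Step 13**
Reactants: 14
Product: 15 (target)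
Conditions: H2 (1 atm), Pd(OH)2/C, THF/MeOH, rt
Reagents that add atoms: none (H2 only)
Why: Hydrogenolysis removes all 15 aryl benzyl ethers. The reaction is run at 1 atm and rt and stopped at full debenzylation, so the benzylic C1–OH is retained. The aryl esters and the C1 and C2–C5 stereocentres are unaffected.

## Compound list

1 | 3,4,5-tris(benzyloxy)benzoic acid | OC(=O)c1cc(OCc2ccccc2)c(OCc2ccccc2)c(OCc2ccccc2)c1 | starting material

2 | 2-iodo-3,4,5-tris(benzyloxy)benzoic acid | OC(=O)c1cc(OCc2ccccc2)c(OCc2ccccc2)c(OCc2ccccc2)c1I | intermediate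

3 | phenyl 4,6-O-benzylidene-1-thio-β-D-glucopyranoside | C([C@@H]1[C@H]([C@@H]([C@H]([C@@H](O1)Sc1ccccc1)O)O)O2)O[C@H]2c1ccccc1 | starting material

4 | 2,3-bis-O-(2-iodo-tribenzylgalloyl) derivative of 3 | C([C@@H]1[C@H]([C@@H]([C@H]([C@@H](O1)Sc1ccccc1)OC(=O)c%11cc(OCc%10ccccc%10)c(OCc%10ccccc%10)c(OCc%10ccccc%10)c%11I)OC(=O)c%11cc(OCc%10ccccc%10)c(OCc%10ccccc%10)c(OCc%10ccccc%10)c%11I)O2)O[C@H]2c1ccccc1 | intermediate

5 | 2,3-O-(S)-hexabenzyl-HHDP-4,6-O-benzylidene thioglucoside | C([C@@H]1[C@H]([C@@H]([C@H]([C@@H](O1)Sc1ccccc1)OC(=O)c%11cc(OCc%10ccccc%10)c(OCc%10ccccc%10)c(OCc%10ccccc%10)c%11-c%12c(OCc%10ccccc%10)c(OCc%10ccccc%10)c(OCc%10ccccc%10)cc%12C(=O)%13)O%13)O2)O[C@H]2c1ccccc1 | intermediate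

6 | 2,3-O-HHDP thioglucoside, 4,6-diol | C([C@@H]1[C@H]([C@@H]([C@H]([C@@H](O1)Sc1ccccc1)OC(=O)c%11cc(OCc%10ccccc%10)c(OCc%10ccccc%10)c(OCc%10ccccc%10)c%11-c%12c(OCc%10ccccc%10)c(OCc%10ccccc%10)c(OCc%10ccccc%10)cc%12C(=O)%13)O%13)O)O | intermediate

7 | 4,6-bis-O-(2-iodo-tribenzylgalloyl) ester of 6 | C([C@@H]1[C@H]([C@@H]([C@H]([C@@H](O1)Sc1ccccc1)OC(=O)c%11cc(OCc%10ccccc%10)c(OCc%10ccccc%10)c(OCc%10ccccc%10)c%11-c%12c(OCc%10ccccc%10)c(OCc%10ccccc%10)c(OCc%10ccccc%10)cc%12C(=O)%13)O%13)OC(=O)c%11cc(OCc%10ccccc%10)c(OCc%10ccccc%10)c(OCc%10ccccc%10)c%11I)OC(=O)c%11cc(OCc%10ccccc%10)c(OCc%10ccccc%10)c(OCc%10ccccc%10)c%11I | intermediate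

8 | phenyl 2,3:4,6-bis-O-[(S)-hexabenzyl-HHDP]-1-thio-β-D-glucopyranoside | C([C@@H]1[C@H]([C@@H]([C@H]([C@@H](O1)Sc1ccccc1)OC(=O)c%11cc(OCc%10ccccc%10)c(OCc%10ccccc%10)c(OCc%10ccccc%10)c%11-c%12c(OCc%10ccccc%10)c(OCc%10ccccc%10)c(OCc%10ccccc%10)cc%12C(=O)%13)O%13)OC(=O)c%14cc(OCc%10ccccc%10)c(OCc%10ccccc%10)c(OCc%10ccccc%10)c%14-c%15c(OCc%10ccccc%10)c(OCc%10ccccc%10)c(OCc%10ccccc%10)cc%15C(=O)%16)O%16 | intermediate

9 | dodeca-O-benzyl pedunculagin (bis-HHDP glucopyranose, lactol, anomers not specified) | C([C@@H]1[C@H]([C@@H]([C@H]([CH](O1)O)OC(=O)c%11cc(OCc%10ccccc%10)c(OCc%10ccccc%10)c(OCc%10ccccc%10)c%11-c%12c(OCc%10ccccc%10)c(OCc%10ccccc%10)c(OCc%10ccccc%10)cc%12C(=O)%13)O%13)OC(=O)c%14cc(OCc%10ccccc%10)c(OCc%10ccccc%10)c(OCc%10ccccc%10)c%14-c%15c(OCc%10ccccc%10)c(OCc%10ccccc%10)c(OCc%10ccccc%10)cc%15C(=O)%16)O%16 | intermediate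

10 | aldehydo-D-glucose N,N-dimethylhydrazone, 2,3:4,6-bis-HHDP, free 5-OH | CN(C)/N=C/[C@H](OC(=O)c%11cc(OCc%10ccccc%10)c(OCc%10ccccc%10)c(OCc%10ccccc%10)c%11-c%12c(OCc%10ccccc%10)c(OCc%10ccccc%10)c(OCc%10ccccc%10)cc%12C(=O)%13)[C@@H](O%13)[C@H](OC(=O)c%14cc(OCc%10ccccc%10)c(OCc%10ccccc%10)c(OCc%10ccccc%10)c%14-c%15c(OCc%10ccccc%10)c(OCc%10ccccc%10)c(OCc%10ccccc%10)cc%15C(=O)%16)[C@H](O)CO%16 | intermediate

11 | 5-O-(2-iodo-tribenzylgalloyl) derivative of 10 | CN(C)/N=C/[C@H](OC(=O)c%11cc(OCc%10ccccc%10)c(OCc%10ccccc%10)c(OCc%10ccccc%10)c%11-c%12c(OCc%10ccccc%10)c(OCc%10ccccc%10)c(OCc%10ccccc%10)cc%12C(=O)%13)[C@@H](O%13)[C@H](OC(=O)c%14cc(OCc%10ccccc%10)c(OCc%10ccccc%10)c(OCc%10ccccc%10)c%14-c%15c(OCc%10ccccc%10)c(OCc%10ccccc%10)c(OCc%10ccccc%10)cc%15C(=O)%16)[C@H](OC(=O)c%17cc(OCc%10ccccc%10)c(OCc%10ccccc%10)c(OCc%10ccccc%10)c%17I)CO%16 | intermediate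

12 | aldehydo-sugar: 5-O-iodogalloyl, 2,3:4,6-bis-HHDP | O=C[C@H](OC(=O)c%11cc(OCc%10ccccc%10)c(OCc%10ccccc%10)c(OCc%10ccccc%10)c%11-c%12c(OCc%10ccccc%10)c(OCc%10ccccc%10)c(OCc%10ccccc%10)cc%12C(=O)%13)[C@@H](O%13)[C@H](OC(=O)c%14cc(OCc%10ccccc%10)c(OCc%10ccccc%10)c(OCc%10ccccc%10)c%14-c%15c(OCc%10ccccc%10)c(OCc%10ccccc%10)c(OCc%10ccccc%10)cc%15C(=O)%16)[C@H](OC(=O)c%17cc(OCc%10ccccc%10)c(OCc%10ccccc%10)c(OCc%10ccccc%10)c%17I)CO%16 | intermediate

13 | C1-aryl lactone (1R-OH), galloyl(O5) aryl iodide, free ortho C–H on the O3 ring | O=C1OC[C@@H](OC(=O)c2cc(OCc%10ccccc%10)c(OCc%10ccccc%10)c(OCc%10ccccc%10)c2I)[C@@H](OC(=O)c2cc(OCc%10ccccc%10)c(OCc%10ccccc%10)c(OCc%10ccccc%10)c2-c2c1cc(OCc%10ccccc%10)c(OCc%10ccccc%10)c2OCc%10ccccc%10)[C@H](OC(=O)c3cc(OCc%10ccccc%10)c(OCc%10ccccc%10)c(OCc%10ccccc%10)c3-c3c(OCc%10ccccc%10)c(OCc%10ccccc%10)c(OCc%10ccccc%10)c4c3C(=O)O5)[C@@H]5[C@@H]4O | intermediate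

14 | pentadeca-O-benzyl castalagin | O=C1OC[C@H]2OC(=O)c3cc(OCc%10ccccc%10)c(OCc%10ccccc%10)c(OCc%10ccccc%10)c3-c3c(OCc%10ccccc%10)c(OCc%10ccccc%10)c(OCc%10ccccc%10)c4c3C(=O)O[C@H]([C@H]3OC(=O)c5c-4c(OCc%10ccccc%10)c(OCc%10ccccc%10)c(OCc%10ccccc%10)c5[C@H]3O)[C@@H]2OC(=O)c2cc(OCc%10ccccc%10)c(OCc%10ccccc%10)c(OCc%10ccccc%10)c2-c2c1cc(OCc%10ccccc%10)c(OCc%10ccccc%10)c2OCc%10ccccc%10 | intermediate

15 | target, CID12302513 (castalagin-type C-glucosidic ellagitannin) | O=C1OC[C@H]2OC(=O)c3cc(O)c(O)c(O)c3-c3c(O)c(O)c(O)c4c3C(=O)O[C@H]([C@H]3OC(=O)c5c-4c(O)c(O)c(O)c5[C@H]3O)[C@@H]2OC(=O)c2cc(O)c(O)c(O)c2-c2c1cc(O)c(O)c2O | target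

## Totals

- Total steps: 13.
- Longest linear sequence: 13 steps (1 → 2 → 4 → 5 → 6 → 7 → 8 → 9 → 10 → 11 → 12 → 13 → 14 → 15). The iodo acid 2 is made in Step 1 and consumed in Step 2, so it lies on the longest path. The commercial thioglucoside 3 joins at Step 2.

## Three steps most likely to fail

1. **Step 12 (Pd C–H arylation).** It forms a tetra-ortho-substituted, 11-membered biaryl, and it may compete with the free C–H positions of the 4,6-HHDP rings.
   - Fallback: switch to Ullmann coupling, with O3 as a 2,6-dihalogallate and O2 as a 2-iodogallate. Install the 4,6-HHDP first, with the 2,3-diol temporarily protected, so that only one aryl-halide pair is present at each coupling. Alternatively, couple the debenzylated pair of rings by Cu/amine oxidative phenol coupling.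
2. **Step 11 (C1 Friedel–Crafts).** Diastereoselectivity at C1 is uncertain, and the benzylic alcohol can ionise under Lewis acid.
   - Fallback: replace it with an intramolecular Cr/Ni Nozaki–Hiyama–Kishi coupling of an aryl iodide on the O2 ring with the aldehyde. This requires using a diiodogallate at O2.
3. **Steps 8–9 (ring-opening and O5 acylation).** Acyl migration from O4 to O5 and the hindered esterification are the risks.
   - Fallback: reduce lactol 9 with NaBH4 to the glucitol, protect 1-OH as TBDPS, acylate O5, remove TBDPS, then oxidise C1 to the aldehyde with Dess–Martin periodinane, giving 12 without a hydrazone.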